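**Strategy.** Each half is a spiro[4.5]decane whose cyclohexane ring carries the C6 methyl carbinol next to the spiro carbon C5, while the cyclopentane carries the C1 carbinol on the other side of C5. This O–C1–C5–C6–O array is read as a β-hydroxy ketone, the retron of a semipinacol rearrangement: an epoxide on a cyclopentene that bears a 2,3-disubstituted cyclopentanol is opened at the future C5, a ring bond of the cyclopentanol shifts, and the cyclohexanone ring, the spiro quaternary centre and the C1 carbinol appear together. Methyl addition, a lactone-based side-chain synthesis and a biomimetic Diels–Alder dimerisation of the tetraene halves complete the route.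

Key step: step 9

Remarks on the chemistry:
- Spiro compounds are named with spiro[4.5]decane locants: C1 = carbinol CH of the cyclopentane, C2 = its side-chain-bearing neighbour, C5 = spiro carbon, C6 = carbonyl or methyl carbinol carbon, C9 = carbon that ends as the enal-bearing ring carbon, C10 = CH carrying the three-carbon chain. In the cyclopentanol precursors 16 and 17, C1' = carbinol carbon, C2' = chain-bearing CH, C3' = silyloxy CH, C5' = CH2.
- The carbinol centres made in steps 7, 14 and 16 are destroyed later; they are drawn as the expected major isomer or left open.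
- In step 5 the enantiomer of the ligand is the one that gives the configuration drawn; the antipode of the ligand would give the other series.

Step 1
Reactants: 1 2-bromocyclopent-2-en-1-one
Product: 2 6-bromo-1,4-dioxaspiro[4.4]non-6-ene
Conditions: ethane-1,2-diol, TsOH·H2O (cat.), benzene, reflux, Dean–Stark
Reagents that add atoms: ethane-1,2-diol, OCCO
Why: Acid-catalysed ketalisation masks the carbonyl so that the vinyl bromide can serve as an α-keto vinyl anion equivalent; no stereocentre is involved.

Step 2
Reactants: 2 6-bromo-1,4-dioxaspiro[4.4]non-6-ene; 3 1-chloro-3-iodopropane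
Product: 6 2-(3-chloropropyl)cyclopent-2-en-1-one, via vinyllithium 4 (not isolated), via alkylated ketal 5 (not isolated)
Conditions: n-BuLi, THF, −78 °C; then 3, DMPU, −78 °C → rt; then aq. oxalic acid, THF, rt
Reagents that add atoms: none
Why: Bromine–lithium exchange gives a vinyllithium that is alkylated by SN2 at the C–I end of 3 (the chloride survives as a latent ester site), and mild acid releases the enone (alkylation of an α-keto vinyl anion equivalent).

Step 3
Reactants: 6 2-(3-chloropropyl)cyclopent-2-en-1-one
Product: 8 (2R,3S)-2-(3-chloropropyl)-3-hydroxycyclopentan-1-one, via boryl ketone 7 (not isolated)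
Conditions: CuCl (3 mol %), NaOtBu (5 mol %), 1-[2-(diphenylphosphino)ferrocenyl]ethyldicyclohexylphosphine (Josiphos, 3 mol %, enantiomer chosen for (2R,3S)-8), B2pin2, MeOH, THF, rt; then NaBO3·4H2O, THF/H2O, 0 °C → rt
Reagents that add atoms: bis(pinacolato)diboron, CC1(C)OB(OC1(C)C)B1OC(C)(C)C(C)(C)O1; sodium perborate, [Na+].[O-]OB=O
Why: Copper-catalysed enantioselective conjugate borylation sets C3 by ligand-controlled face selection, protonation of the enolate by MeOH with base equilibration places the chain trans at C2, and perborate oxidises C–B to C–O with retention.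

Step 4
Reactants: 8 (2R,3S)-2-(3-chloropropyl)-3-hydroxycyclopentan-1-one
Product: 9 (2R,3S)-2-(3-chloropropyl)-3-(triethylsilyloxy)cyclopentan-1-one
Conditions: Et3SiCl, imidazole, CH2Cl2, 0 °C
Reagents that add atoms: chlorotriethylsilane, CC[Si](Cl)(CC)CC
Why: Silylation of the secondary alcohol keeps this oxygen from adding to the epoxide in step 9 and blocks β-elimination; no stereocentre changes.

Step 5
Reactants: 10 cyclopent-2-en-1-one; 11 (1,3-dioxolan-2-ylmethyl)magnesium bromide
Product: 13 (S)-3-(1,3-dioxolan-2-ylmethyl)cyclopent-1-en-1-yl trifluoromethanesulfonate, via magnesium enolate 12 (not isolated)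
Conditions: CuBr·SMe2 (5 mol %), (R)-1-[(S)-2-(diphenylphosphino)ferrocenyl]ethyldicyclohexylphosphine (6 mol %), tBuOMe, −75 °C; then N-(5-chloropyridin-2-yl)bis(trifluoromethanesulfonimide), THF, −75 → 0 °C
Reagents that add atoms: N-(5-chloropyridin-2-yl)bis(trifluoromethanesulfonimide), FC(F)(F)S(=O)(=O)N(c1ccc(Cl)cn1)S(=O)(=O)C(F)(F)F
Why: Copper-catalysed asymmetric conjugate addition of the Grignard reagent sets the C3 centre under ligand control, and O-triflation of the regiodefined enolate fixes the double bond between C1 and C2.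

Step 6
Reactants: 13 (S)-3-(1,3-dioxolan-2-ylmethyl)cyclopent-1-en-1-yl trifluoromethanesulfonate
Product: 14 (S)-[3-(1,3-dioxolan-2-ylmethyl)cyclopent-1-en-1-yl]trimethylstannane
Conditions: Pd(PPh3)4 (5 mol %), Me3SnSnMe3, LiCl, THF, 65 °C
Reagents that add atoms: hexamethylditin, C[Sn](C)(C)[Sn](C)(C)C
Why: Palladium-catalysed stannylation of an enol triflate (oxidative addition, transmetalation with the distannane, reductive elimination) keeps the alkene position and the stereocentre.

Step 7
Reactants: 14 (S)-[3-(1,3-dioxolan-2-ylmethyl)cyclopent-1-en-1-yl]trimethylstannane; 9 (2R,3S)-2-(3-chloropropyl)-3-(triethylsilyloxy)cyclopentan-1-one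
Product: 16 (2R,3S)-2-(3-chloropropyl)-1-[(S)-3-(1,3-dioxolan-2-ylmethyl)cyclopent-1-en-1-yl]-3-(triethylsilyloxy)cyclopentan-1-ol, via vinyllithium 15 (not isolated)
Conditions: MeLi, THF, −78 → −40 °C; then anhydrous CeCl3, −78 °C; then 9, −78 °C; aq. NH4Cl
Reagents that add atoms: none
Why: Tin–lithium exchange followed by cerium-mediated 1,2-addition (which suppresses enolisation of the α-stereocentre) should deliver the cyclopentenyl group trans to the adjacent chain; this carbinol centre is lost in step 9.

Step 8
Reactants: 16 tertiary allylic alcohol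
Product: 17 epoxy alcohol (oxirane across the cyclopentene double bond, oxygen anti to the dioxolanylmethyl group)
Conditions: VO(acac)2 (5 mol %), tBuOOH (decane), CH2Cl2, 0 °C
Reagents that add atoms: tert-butyl hydroperoxide, CC(C)(C)OO
Why: Vanadium-catalysed hydroxyl-directed epoxidation touches only the allylic alkene, and the oxidant should approach the cyclopentene face opposite the allylic dioxolanylmethyl substituent (steric control by the C3 centre of the cyclopentene).

Step 9
Reactants: 17 epoxy alcohol
Product: 18 10-(3-chloropropyl)-2-(1,3-dioxolan-2-ylmethyl)-1-hydroxy-9-(triethylsilyloxy)spiro[4.5]decan-6-one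
Conditions: ZnBr2 (1 equiv), CH2Cl2, 0 °C → rt
Reagents that add atoms: none
Why: Coordination of ZnBr2 to the epoxide weakens the C–O bond at the fully substituted epoxide carbon, and the ring bond C1'–C2' of the cyclopentanol shifts to that carbon in concert with opening while the carbinol carbon becomes the C6 ketone (semipinacol rearrangement of a 2,3-epoxy alcohol). The closest known reaction type is the Lewis-acid-promoted rearrangement of α-hydroxy epoxides derived from 1-(cycloalkenyl)cycloalkanols to spirocyclic β-hydroxy ketones. No ring is closed by cyclisation: the six-membered ring arises by insertion of the epoxide carbon into the five-membered carbinol ring through a 1,2-alkyl shift (cyclopentanol to cyclohexanone). The spiro centre C5 is set stereospecifically because the migrating carbon enters anti to the departing epoxide oxygen, which places C10 cis to the C2 substituent; the C1 carbinol keeps the epoxide configuration (trans to the C2 substituent), and C10 migrates with retention. The step needs opening at the tertiary rather than the secondary epoxide carbon and migration of the secondary carbon C2' rather than the methylene C5'; the first is secured by the tertiary carbinol-bearing terminus, the second by the higher migratory aptitude of the more substituted carbon, and the silyl ether keeps the neighbouring oxygen from attacking the epoxide.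

Step 10
Reactants: 18 spiro β-hydroxy ketone
Product: 20 2-[10-(3-chloropropyl)-1,6,9-trihydroxy-6-methylspiro[4.5]decan-2-yl]acetaldehyde, via methyl carbinol 19 (not isolated)
Conditions: MeLi, anhydrous CeCl3, THF, −78 °C; then 2 M HCl, THF, rt
Reagents that add atoms: methyllithium, [Li]C; water, O
Why: Organocerium methyl addition to the hindered ketone should occur on the face opposite the C10 chain and the C1 branch of the cyclopentane (steric approach control), setting C6 with the methyl cis to C4; aqueous acid then cleaves the silyl ether and the acetal.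

Step 11
Reactants: 20 trihydroxy aldehyde
Product: 21 2-[10-(3-chloropropyl)-6-hydroxy-6-methyl-1,9-dioxospiro[4.5]decan-2-yl]acetic acid
Conditions: RuCl3·xH2O (5 mol %), NaIO4, MeCN/EtOAc/H2O, 0 °C → rt
Reagents that add atoms: sodium periodate, [Na+].[O-]I(=O)(=O)=O; water, O
Why: Catalytic RuO4 oxidises both secondary alcohols to ketones and the aldehyde to the acid in a weakly acidic medium that should not enolise the α-centres C2 and C10; the wrongly configured C1 carbinol is erased for re-setting.

Step 12
Reactants: 21 diketo acid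
Product: 23 keto lactone (γ-lactone between the C1 oxygen and the acetic acid arm on C2, cis-fused), via hydroxy acid 22 (not isolated)
Conditions: Me4NBH(OAc)3, MeCN/AcOH, −20 °C; then TsOH·H2O (cat.), CH2Cl2, rt
Reagents that add atoms: none
Why: Exchange of the tertiary C6 hydroxyl onto boron and intramolecular hydride delivery (Evans–Saksena directed reduction) reduces only the β-hydroxy ketone at C1 from the face of C6, which places the new hydroxyl cis to the acetic acid arm and to C10 so that it lactonises; the C9 ketone has no directing hydroxyl within reach and is left.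

Step 13
Reactants: 24 ethyl prop-1-enyl ether
Product: 26 (Z)-2-bromo-1-ethoxyprop-1-ene, via dibromo ether 25 (not isolated)
Conditions: Br2, CH2Cl2, −78 °C; then Et3N, −78 → 40 °C
Reagents that add atoms: bromine, BrBr
Why: Bromine addition followed by loss of HBr through the α-bromo ether (oxocarbenium) gives the β-bromo enol ether, the known route to 2-alkoxyvinyl bromides.

Step 14
Reactants: 26 (Z)-2-bromo-1-ethoxyprop-1-ene; 23 keto lactone
Product: 28 tertiary allylic alcohol (23 with C9 converted into C(OH)[(Z)-1-ethoxyprop-1-en-2-yl]), via alkenyllithium 27 (not isolated)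
Conditions: tBuLi (2 equiv per 26), Et2O/THF, −78 °C; then anhydrous CeCl3; then 23, −78 °C; pH 7 buffer
Reagents that add atoms: none
Why: Bromine–lithium exchange gives the chelated 2-ethoxyalkenyllithium, whose cerium-mediated addition is faster at the ketone than at the lactone and avoids enolisation at C10; this carbinol centre is lost in step 20.

Step 15
Reactants: 29 β-myrcene; 30 (E)-crotonaldehyde
Product: 31 (2E)-8-methyl-4-methylidenenona-2,7-dienal
Conditions: second-generation Hoveyda–Grubbs catalyst RuCl2(H2IMes)(=CH-C6H4-2-OiPr) (3 mol %), CH2Cl2, 40 °C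
Reagents that add atoms: none
Why: Cross-metathesis should engage only the monosubstituted alkene of the diene, because the 1,1-disubstituted and trisubstituted alkenes are much slower, and gives the E enal.

Step 16
Reactants: 28 tertiary allylic alcohol; 31 (2E)-8-methyl-4-methylidenenona-2,7-dienal
Product: 32 β-hydroxy lactone (aldol adduct at the lactone α-carbon; both new centres left open)
Conditions: LiN(iPr)2 (3.3 equiv), THF, −78 °C; then 31, −78 °C; aq. NH4Cl
Reagents that add atoms: none
Why: After deprotonation of the two tertiary hydroxyls the lactone lithium enolate adds 1,2 to the dienal (aldol addition); both new centres disappear in step 17.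

Step 17
Reactants: 32 β-hydroxy lactone
Product: 34 (E)-α-alkylidene lactone, via allylic acetate 33 (not isolated)
Conditions: Ac2O, Et3N, DMAP (cat.), CH2Cl2, 0 °C; then DBU, rt
Reagents that add atoms: acetic anhydride, CC(=O)OC(C)=O
Why: Selective acetylation of the secondary alcohol and E1cB elimination should give the thermodynamically preferred E alkylidene lactone with the dienyl chain anti to the carbonyl, which is the geometry of the trisubstituted alkene in the target.

Step 18
Reactants: 34 (E)-α-alkylidene lactone
Product: 35 tetraol (C1–OH, allylic CH2OH, C6–OH, C9–OH; 3-chloropropyl chain)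
Conditions: iBu2AlH (6 equiv), CH2Cl2, −78 → −20 °C; aq. Rochelle salt
Reagents that add atoms: none
Why: 1,2-Reduction of the unsaturated lactone through the lactol gives the C1 alcohol and the allylic primary alcohol; the alkyl chloride and the enol ether are inert to the hydride.

Step 19
Reactants: 35 tetraol; 36 tetradecanoic acid
Product: 37 myristate ester of 35
Conditions: Cs2CO3, NaI (cat.), DMF, 45 °C, dark
Reagents that add atoms: none
Why: SN2 displacement of the primary chloride by caesium tetradecanoate (iodide catalysis) forms the ester at the chain terminus only, so that no hydroxyl needs protection.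

Step 20
Reactants: 37 myristate ester
Product: 38 monomer, 3-[(1R,2S,5S,6S,10R)-1,6-dihydroxy-2-[(2E,4E)-1-hydroxy-10-methyl-6-methylideneundeca-2,4,9-trien-2-yl]-6-methyl-9-[(Z)-1-oxopropan-2-ylidene]spiro[4.5]decan-10-yl]propyl tetradecanoate
Conditions: PPTS (cat.), THF/H2O, 0 °C → rt
Reagents that add atoms: water, O
Why: Acid ionises the tertiary allylic alcohol with help from the enol ether, and hydrolysis of the oxocarbenium ion gives the tetrasubstituted enal (formyl-olefination by allylic transposition); the Z isomer, with the small formyl group syn to the substituted C10 and the methyl syn to the C8 methylene, should be favoured.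

Step 21
Reactants: 38 monomer (two molecules)
Product: 39 CNP0458412.1
Conditions: toluene (concentrated), BHT (cat.), 70 °C, argon, dark
Reagents that add atoms: none
Why: Thermal Diels–Alder dimerisation: the CH=CH–C(R)=CH2 diene of one molecule adds to the terminal 1,1-disubstituted alkene of the triene of a second, with regiochemistry set by the large frontier coefficients at the two CH2 termini; the drawn ring configuration needs the dienyl branch exo, the remote stereocentres should not bias the face of addition, and stereoisomers at the central ring have to be removed by HPLC.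

Compound list
1 | 2-bromocyclopent-2-en-1-one | O=C1CCC=C1Br | starting material
2 | 6-bromo-1,4-dioxaspiro[4.4]non-6-ene | BrC1=CCCC12OCCO2 | intermediate
3 | 1-chloro-3-iodopropane | ClCCCI | starting material
4 | (1,4-dioxaspiro[4.4]non-6-en-6-yl)lithium | [Li]C1=CCCC12OCCO2 | intermediate
5 | 6-(3-chloropropyl)-1,4-dioxaspiro[4.4]non-6-ene | ClCCCC1=CCCC12OCCO2 | intermediate
6 | 2-(3-chloropropyl)cyclopent-2-en-1-one | O=C1CCC=C1CCCCl | intermediate
7 | (2R,3S)-2-(3-chloropropyl)-3-(4,4,5,5-tetramethyl-1,3,2-dioxaborolan-2-yl)cyclopentan-1-one (trans) | ClCCC[C@@H]1[C@@H](B2OC(C)(C)C(C)(C)O2)CCC1=O | intermediate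
8 | (2R,3S)-2-(3-chloropropyl)-3-hydroxycyclopentan-1-one (trans) | ClCCC[C@@H]1[C@@H](O)CCC1=O | intermediate
9 | (2R,3S)-2-(3-chloropropyl)-3-(triethylsilyloxy)cyclopentan-1-one | ClCCC[C@@H]1[C@@H](O[Si](CC)(CC)CC)CCC1=O | intermediate
10 | cyclopent-2-en-1-one | O=C1C=CCC1 | starting material
11 | (1,3-dioxolan-2-ylmethyl)magnesium bromide | Br[Mg]CC1OCCO1 | starting material
12 | bromomagnesium (S)-3-(1,3-dioxolan-2-ylmethyl)cyclopent-1-en-1-olate | Br[Mg]OC1=C[C@H](CC2OCCO2)CC1 | intermediate
13 | (S)-3-(1,3-dioxolan-2-ylmethyl)cyclopent-1-en-1-yl trifluoromethanesulfonate | FC(F)(F)S(=O)(=O)OC1=C[C@H](CC2OCCO2)CC1 | intermediate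
14 | (S)-[3-(1,3-dioxolan-2-ylmethyl)cyclopent-1-en-1-yl]trimethylstannane | C[Sn](C)(C)C1=C[C@H](CC2OCCO2)CC1 | intermediate
15 | (S)-[3-(1,3-dioxolan-2-ylmethyl)cyclopent-1-en-1-yl]lithium | [Li]C1=C[C@H](CC2OCCO2)CC1 | intermediate
16 | (2R,3S)-2-(3-chloropropyl)-1-[(S)-3-(1,3-dioxolan-2-ylmethyl)cyclopent-1-en-1-yl]-3-(triethylsilyloxy)cyclopentan-1-ol, cyclopentenyl trans to the chloropropyl chain | ClCCC[C@@H]1[C@@H](O[Si](CC)(CC)CC)CC[C@@]1(O)C2=C[C@H](CC3OCCO3)CC2 | intermediate
17 | epoxide of 16 across the cyclopentene double bond, oxygen anti to the dioxolanylmethyl group | ClCCC[C@@H]1[C@@H](O[Si](CC)(CC)CC)CC[C@@]1(O)[C@]23O[C@H]2[C@H](CC4OCCO4)CC3 | intermediate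
18 | 10-(3-chloropropyl)-2-(1,3-dioxolan-2-ylmethyl)-1-hydroxy-9-(triethylsilyloxy)spiro[4.5]decan-6-one (C10 cis to the C2 substituent across C5; 1-OH trans to the C2 substituent; chain on C10 cis to C1; 9-O trans to the chain) | ClCCC[C@@H]1[C@@H](O[Si](CC)(CC)CC)CCC(=O)[C@@]12CC[C@@H](CC3OCCO3)[C@@H]2O | intermediate
19 | 6-methyl-6-ol from 18 (methyl cis to C4, hydroxyl cis to C1), silyl ether and acetal still present | ClCCC[C@@H]1[C@@H](O[Si](CC)(CC)CC)CC[C@](C)(O)[C@@]12CC[C@@H](CC3OCCO3)[C@@H]2O | intermediate
20 | 2-[10-(3-chloropropyl)-1,6,9-trihydroxy-6-methylspiro[4.5]decan-2-yl]acetaldehyde (1-OH trans to the C2 arm) | ClCCC[C@@H]1[C@@H](O)CC[C@](C)(O)[C@@]12CC[C@@H](CC=O)[C@@H]2O | intermediate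
21 | 2-[10-(3-chloropropyl)-6-hydroxy-6-methyl-1,9-dioxospiro[4.5]decan-2-yl]acetic acid | ClCCC[C@@H]1C(=O)CC[C@](C)(O)[C@@]12CC[C@@H](CC(=O)O)C2=O | intermediate
22 | 2-[10-(3-chloropropyl)-1,6-dihydroxy-6-methyl-9-oxospiro[4.5]decan-2-yl]acetic acid (1-OH cis to the C2 arm and to C10) | ClCCC[C@@H]1C(=O)CC[C@](C)(O)[C@@]12CC[C@@H](CC(=O)O)[C@H]2O | intermediate
23 | keto lactone: γ-lactone of 22, cis-fused to the cyclopentane, spiro-linked to the 9-oxo-6-hydroxy-6-methylcyclohexane | ClCCC[C@@H]1C(=O)CC[C@](C)(O)[C@@]12CC[C@@H](CC(=O)O3)[C@H]23 | intermediate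
24 | ethyl prop-1-enyl ether (E/Z mixture) | CCOC=CC | starting material
25 | 1,2-dibromo-1-ethoxypropane | CCOC(Br)C(C)Br | intermediate
26 | (Z)-2-bromo-1-ethoxyprop-1-ene | CCO/C=C(\Br)C | intermediate
27 | (1-ethoxyprop-1-en-2-yl)lithium, lithium cis to the ethoxy group | CCO/C=C(\[Li])C | intermediate
28 | 23 with C9 as C(OH)[(Z)-1-ethoxyprop-1-en-2-yl], hydroxyl cis to the chloropropyl chain | ClCCC[C@@H]1[C@@](O)(/C(C)=C\OCC)CC[C@](C)(O)[C@@]12CC[C@@H](CC(=O)O3)[C@H]23 | intermediate
29 | β-myrcene | C=CC(=C)CCC=C(C)C | starting material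
30 | (E)-crotonaldehyde | C/C=C/C=O | starting material
31 | (2E)-8-methyl-4-methylidenenona-2,7-dienal | O=C/C=C/C(=C)CCC=C(C)C | intermediate
32 | aldol adduct of the lactone α-carbon of 28 with 31 (α-carbon and carbinol carbon undefined) | ClCCC[C@@H]1[C@@](O)(/C(C)=C\OCC)CC[C@](C)(O)[C@@]12CC[C@@H](C(C(O)/C=C/C(=C)CCC=C(C)C)C(=O)O3)[C@H]23 | intermediate
33 | acetate of the secondary alcohol of 32 | ClCCC[C@@H]1[C@@](O)(/C(C)=C\OCC)CC[C@](C)(O)[C@@]12CC[C@@H](C(C(OC(C)=O)/C=C/C(=C)CCC=C(C)C)C(=O)O3)[C@H]23 | intermediate
34 | (E)-α-alkylidene lactone (dienyl chain anti to the lactone carbonyl) | ClCCC[C@@H]1[C@@](O)(/C(C)=C\OCC)CC[C@](C)(O)[C@@]12CC[C@@H](/C(=C\C=C\C(=C)CCC=C(C)C)C(=O)O3)[C@H]23 | intermediate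
35 | tetraol from reduction of 34 (C1–OH cis to the C2 side chain; allylic CH2OH; chloropropyl chain) | ClCCC[C@@H]1[C@@](O)(/C(C)=C\OCC)CC[C@](C)(O)[C@@]12CC[C@@H](/C(=C\C=C\C(=C)CCC=C(C)C)CO)[C@H]2O | intermediate
36 | tetradecanoic acid (myristic acid) | CCCCCCCCCCCCCC(=O)O | starting material
37 | tetradecanoate ester of 35 at the chain terminus | CCCCCCCCCCCCCC(=O)OCCC[C@@H]1[C@@](O)(/C(C)=C\OCC)CC[C@](C)(O)[C@@]12CC[C@@H](/C(=C\C=C\C(=C)CCC=C(C)C)CO)[C@H]2O | intermediate
38 | monomer, 3-[(1R,2S,5S,6S,10R)-1,6-dihydroxy-2-[(2E,4E)-1-hydroxy-10-methyl-6-methylideneundeca-2,4,9-trien-2-yl]-6-methyl-9-[(Z)-1-oxopropan-2-ylidene]spiro[4.5]decan-10-yl]propyl tetradecanoate | CCCCCCCCCCCCCC(=O)OCCC[C@@H]1/C(=C(/C)C=O)CC[C@](C)(O)[C@@]12CC[C@@H](/C(=C\C=C\C(=C)CCC=C(C)C)CO)[C@H]2O | intermediate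
39 | CNP0458412.1, Diels–Alder dimer of 38 (central cyclohexene with the dienyl branch on the quaternary carbon trans to the alkenyl branch on the adjacent CH) | CCCCCCCCCCCCCC(=O)OCCC[C@@H]1/C(=C(/C)C=O)CC[C@](C)(O)[C@@]12CC[C@@H](/C(=C\C=C\[C@@]1(CCC=C(C)C)CCC(CCC=C(C)C)=C[C@@H]1/C=C(/CO)[C@@H]1CC[C@]3([C@H](CCCOC(=O)CCCCCCCCCCCCC)/C(=C(/C)C=O)CC[C@]3(C)O)[C@@H]1O)CO)[C@H]2O | target

Total step count: 21. Longest linear sequence: 17 steps (steps 1–4, 7–12, 14, 16–21).

Steps most likely to fail

Step 21. The bimolecular cycloaddition may proceed with little exo/endo and facial discrimination and through competing diene/dienophile pairings, and the tetraene may polymerise. Fallback, setting out from 38 and coming back at 39: the allylic primary hydroxyls of two molecules of 38 are joined with iPr2SiCl2 (0.5 equiv), imidazole, DMF, 0 °C to the bis(allyloxy)diisopropylsilane F1. Heating F1 in dilute toluene (BHT, 90 °C) should effect a silicon-tethered intramolecular Diels–Alder reaction through a 13-membered tether ring, which allows only the required pairing and places the two enantiopure spirocycles next to the reacting termini, to give the silylene-tethered cycloadduct F2. HF·pyridine, THF, 0 °C then removes the silylene and returns 39.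

Step 9. The zinc-activated tertiary epoxide may instead lose a proton to an allylic alcohol, be intercepted by the acetal oxygen, lose the silyl group or shift the methylene ring bond. Fallback, setting out from 16 and coming back at 23: bromonium-triggered semipinacol rearrangement of 16 (NBS, propylene oxide, iPrOH/CH2Cl2, −20 °C) should give the spiro β-bromo ketone F3, with bromine trans to the C2 substituent and the spiro centre as in 18. MeLi/CeCl3, THF, −78 °C, then 2 M HCl gives the bromo aldehyde F4, and NaClO2, NaH2PO4, 2-methylbut-2-ene, tBuOH/H2O gives the bromo acid F5. Cs2CO3, DMF, 40 °C closes the hydroxy lactone F6 by intramolecular SN2 displacement of bromide, which inverts C1 directly to the cis-fused configuration. Dess–Martin periodinane, NaHCO3, CH2Cl2 oxidises the C9 carbinol and returns 23.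

Step 5. The magnesium enolate may add to unreacted cyclopentenone before triflation, and the enantioselectivity of the Grignard addition to the five-membered enone may be insufficient. Fallback, setting out from 11 and coming back at 13: 11 is added to purchased 3-ethoxycyclopent-2-en-1-one F7 (THF, 0 °C), and work-up with dilute aqueous oxalic acid (Stork–Danheiser transposition) gives 3-(1,3-dioxolan-2-ylmethyl)cyclopent-2-en-1-one F8. Copper hydride-catalysed asymmetric conjugate reduction (CuCl, NaOtBu, (R)-p-tol-BINAP, Ph2SiH2, toluene, −78 → 0 °C) gives the diphenylsilyl enol ether F9. MeLi in THF cleaves F9 to the enolate, and N-(5-chloropyridin-2-yl)bis(trifluoromethanesulfonimide) triflates it to 13.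

Further compounds
F1 | step 21 | bis(allyloxy)diisopropylsilane from two molecules of 38 | CCCCCCCCCCCCCC(=O)OCCC[C@@H]1/C(=C(/C)C=O)CC[C@](C)(O)[C@@]12CC[C@@H](/C(=C\C=C\C(=C)CCC=C(C)C)CO[Si](C(C)C)(C(C)C)OC/C(=C/C=C/C(=C)CCC=C(C)C)[C@@H]3CC[C@]4([C@H](CCCOC(=O)CCCCCCCCCCCCC)/C(=C(/C)C=O)CC[C@]4(C)O)[C@@H]3O)[C@H]2O
F2 | step 21 | silylene-tethered cycloadduct | CCCCCCCCCCCCCC(=O)OCCC[C@@H]1/C(=C(/C)C=O)CC[C@](C)(O)[C@@]12CC[C@@H](/C(=C\C=C\[C@@]1(CCC=C(C)C)CCC(CCC=C(C)C)=C[C@@H]1/C=C(/CO[Si]5(C(C)C)C(C)C)[C@@H]1CC[C@]3([C@H](CCCOC(=O)CCCCCCCCCCCCC)/C(=C(/C)C=O)CC[C@]3(C)O)[C@@H]1O)CO5)[C@H]2O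
F3 | step 9 | spiro β-bromo ketone | ClCCC[C@@H]1[C@@H](O[Si](CC)(CC)CC)CCC(=O)[C@@]12CC[C@@H](CC3OCCO3)[C@@H]2Br
F4 | step 9 | bromo aldehyde | ClCCC[C@@H]1[C@@H](O)CC[C@](C)(O)[C@@]12CC[C@@H](CC=O)[C@@H]2Br
F5 | step 9 | bromo acid | ClCCC[C@@H]1[C@@H](O)CC[C@](C)(O)[C@@]12CC[C@@H](CC(=O)O)[C@@H]2Br
F6 | step 9 | hydroxy lactone | ClCCC[C@@H]1[C@@H](O)CC[C@](C)(O)[C@@]12CC[C@@H](CC(=O)O3)[C@H]23
F7 | step 5 | 3-ethoxycyclopent-2-en-1-one | CCOC1=CC(=O)CC1
F8 | step 5 | 3-(1,3-dioxolan-2-ylmethyl)cyclopent-2-en-1-one | O=C1C=C(CC2OCCO2)CC1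
F9 | step 5 | diphenylsilyl enol ether | [SiH](c1ccccc1)(c1ccccc1)OC1=C[C@H](CC2OCCO2)CC1
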